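1. Target could not outgrow the reagent charged, as I took one reagent to go into each target, and by that route the substrate could not fall further than the reagent allowed.

| setting | north-west | south | flask |
|---|---|---|---|
| substrate | 0.10 M | 0.10 M | 0.10 M |
| reagent | 0.050 M | 0.050 M | 0.0500 M |
| free catalyst | 0.50 mM | 0.34 mM | 0.50 mM |
| remark | the very flask that is asked about, followed so far | run made earlier |  |
| time |  |  | 80 min |

| run | time / min | target / % | catalyst intermediate C / % | substrate / % | catalyst intermediate B / % | isomer of the product / % |
|---|---|---|---|---|---|---|
| north-west | 6.00 | 0.6 | 1.0 | 94.3 | 0 | 0 |
| north-west | 12.0 | 6.5 | 0.2 | 90.4 | 2.8 | 0.7 |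
| north-west | 20.0 | 12.1 | 0 | 86.4 | 0.5 | 0 |
| north-west | 25.0 | 11.5 | 0 | 80.8 | 0.6 | 0.2 |
| south | 8.00 | 3.3 | 0 | 95.7 | 0 | 0 |
| south | 15.0 | 5.0 | 0 | 92.1 | 0 | 0.5 |
| south | 25.0 | 10.4 | 1.0 | 86.5 | 0 | 0 |
| south | 30.0 | 12.3 | 0 | 82.6 | 0 | 0 |

(standard deviation of a reading: 1 percentage point)

- a reading or a percentage of target counts all its forms, free or not

- the species in which most of what was charged as substrate, at 80 min sits (target / substrate / isomer of the product / catalyst intermediate B / catalyst intermediate C)
- the largest share itself, whichever of these holds it, in percent of the substrate charged

2. So I carried one number, the reagent share, here 50.0%, which is the reagent charged as a percentage of the substrate charged. On that route it is the ceiling of target, and what remains, 50.0%, is the floor of substrate. The zero of this scale is a share of one half, the tie where ceiling and floor meet. This flask sits exactly at half, with the reagent as limiting reagent.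

3. The south run differed from the north-west run in free catalyst, 0.34 mM against 0.50 mM. The north-west run had lost 19 percentage points of substrate by 25.0 min, and the south run 17 points by 30.0 min. Read as straight lines, with the scatter of the readings, those losses reach the floor at 65.1 min and 86.2 min. So the south run was the slower, but it headed for the same floor, because its share was the same.

4. The north-west line arrives before the asked time, so on my route I expected this flask to reach the tie by then, where substrate and target stand level, and any shortfall of the tie to leave substrate ahead. I therefore committed to substrate as the largest share, with a tie as the worst case, at no less than the floor. My reckoning gave that bound and no central figure.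

5. The forecast said substrate at 57%, within 50% to 68%, on the ground that “the reagent is only half the substrate”.

6. The flask gave substrate at 54.8% and target at 32.7%, so the substrate stood 4.8 points above the floor and the target 17 points under the ceiling.

7. The equations behind the flask were these.

    reagent + free catalyst → catalyst intermediate A (k = 162 /M/min)
    substrate + catalyst intermediate A → catalyst intermediate B (k = 50.9 /M/min)
    catalyst intermediate B ⇌ catalyst intermediate C (K = 1.29, k = 5.04 /min)
    catalyst intermediate C → free catalyst + target (k = 5.46 /min)
    target + free catalyst ⇌ isomer of the product + free catalyst, rate k5*[free catalyst]*[target] forward; the back reaction follows from the equilibrium constant (K = 0.523, k = 9.41 /M/min)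
    2 substrate → homo dimer (k = 0.0122 /M/min)
    reagent + target ⇌ idle adduct, settled at all times (K = 83.6 /M)

8. The flask also held homo dimer at 11.0%, a route for substrate outside my share, yet the lead of substrate over target, 22 points, was larger. The neighbour charged with 0.060 M of substrate has a reagent share of 83.3%, above the tie, with a floor of 16.7%. That neighbour ended with target ahead, at 49.0% against substrate at 43.7%.

(The earlier runs and the new flask stem from a simulated flask on assumed constants.)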